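The benzene ring of gentiside E is numbered C1 (bearing the ester carbon C7), C2 and C3 (the two hydroxyl carbons) and C4–C6 (CH). All three substituents sit on the contiguous C1–C2–C3 triad, while the C4–C5 bond joins two unsubstituted carbons. The route therefore builds the triad on an acyclic beta-keto ester and closes the carbocycle at C4–C5 by ring-closing olefin metathesis. The precursor is an octadecyl beta-keto ester carrying an allyl group on C1 and a benzyloxy group plus a vinyl group on C3. Metathesis delivers, in one operation, the complete six-membered ring at the dihydroarene oxidation level; dehydrogenation and debenzylation finish the catechol.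

Key step: step 6

Assumption: racemic methyl 2-hydroxybut-3-enoate is used and all sp3 intermediates are carried as racemates or diastereomer mixtures, because both stereocentres become aromatic carbons and the target is achiral.

Step 1
Reactants: 1 methyl 2-hydroxybut-3-enoate (racemic)
Product: 2 methyl 2-(benzyloxy)but-3-enoate (racemic)
Conditions: BnOC(=NH)CCl3 (1.3 equiv), TfOH (5 mol%), CH2Cl2/cyclohexane 1:2, 0 °C to rt
Reagents that add atoms: benzyl 2,2,2-trichloroacetimidate, N=C(OCc1ccccc1)C(Cl)(Cl)Cl
Why: Acid-catalysed benzyl transfer from the trichloroacetimidate (O-benzylation through a benzyl cation equivalent) etherifies the secondary allylic alcohol without base, so the acidic alpha-hydrogen between ester and vinyl group is left alone and the double bond should not move into conjugation; no stereocentre is set and the material stays racemic.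

Step 2
Reactants: 2 methyl 2-(benzyloxy)but-3-enoate (racemic)
Product: 3 2-(benzyloxy)but-3-enoic acid (racemic)
Conditions: LiOH·H2O (1.5 equiv), THF/H2O 3:1, 0 °C; then 1 M HCl to pH 2
Reagents that add atoms: lithium hydroxide monohydrate, [Li+].[OH-].O
Why: Saponification (addition–elimination of hydroxide at the ester carbonyl) should outrun alpha-deprotonation at 0 °C because the alpha-alkoxy ester is activated towards hydroxide, and the carboxylate formed is no longer acidic at the alpha-carbon, so the vinyl group should stay in place.

Step 3
Reactants: 3 2-(benzyloxy)but-3-enoic acid (racemic); 4 Meldrum's acid (2,2-dimethyl-1,3-dioxane-4,6-dione)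
Product: 5 5-[2-(benzyloxy)-1-hydroxybut-3-en-1-ylidene]-2,2-dimethyl-1,3-dioxane-4,6-dione (racemic; enol form of the acyl Meldrum's acid)
Conditions: DCC (1.1 equiv), DMAP (1.5 equiv), CH2Cl2, 0 °C to rt; filter; cold 1 M KHSO4 wash; used crude
Reagents that add atoms: none
Why: Carbodiimide-mediated C-acylation of Meldrum's acid (first half of the Oikawa–Yonemitsu beta-keto ester synthesis) proceeds through an N-acylpyridinium that is attacked by the Meldrum's acid anion, and the strongly acidic product is held as its unreactive enolate until the acidic wash.

Step 4
Reactants: 5 5-[2-(benzyloxy)-1-hydroxybut-3-en-1-ylidene]-2,2-dimethyl-1,3-dioxane-4,6-dione; 6 1-octadecanol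
Product: 8 octadecyl 4-(benzyloxy)-3-oxohex-5-enoate (racemic), via acylketene 7 (not isolated)
Conditions: 1-octadecanol (1.05 equiv), toluene, 100 °C
Reagents that add atoms: none
Why: Heating the acyl Meldrum's acid expels acetone and CO2 in a retro-hetero-Diels–Alder fragmentation to the acylketene 7, which the primary alcohol captures under neutral conditions (acylketene alcoholysis), so no base touches the enolisable C4 hydrogen.

Step 5
Reactants: 8 octadecyl 4-(benzyloxy)-3-oxohex-5-enoate (racemic); 9 allyl bromide (3-bromoprop-1-ene)
Product: 10 octadecyl 2-allyl-4-(benzyloxy)-3-oxohex-5-enoate (mixture of diastereomers, each racemic)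
Conditions: K2CO3 (1.5 equiv), allyl bromide (1.0 equiv), acetone, 40 °C
Reagents that add atoms: none
Why: In this C-alkylation of a beta-keto ester, K2CO3 deprotonates only the doubly activated C2 position and the stabilised enolate displaces bromide from the allylic halide in an SN2 reaction, the limiting amount of allyl bromide curbing double alkylation; the new C2 stereocentre is uncontrolled and needs no control because it becomes an aromatic carbon.

Step 6
Reactants: 10 octadecyl 2-allyl-4-(benzyloxy)-3-oxohex-5-enoate (mixture of diastereomers)
Product: 11 octadecyl 5-(benzyloxy)-6-oxocyclohex-3-ene-1-carboxylate (mixture of diastereomers, in equilibrium with its enol)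
Conditions: second-generation Grubbs catalyst (H2IMes)(PCy3)Cl2Ru=CHPh (5 mol%), degassed CH2Cl2 (0.005 M), 40 °C; ethyl vinyl ether quench; short neutral silica plug; used directly
Reagents that add atoms: none
Why: Ring-closing olefin metathesis by the Chauvin mechanism: the ruthenium benzylidene should first exchange with the unhindered allyl terminus, the new alkylidene then adds to the vinyl group on the benzyloxy-bearing carbon in a [2+2] cycloaddition to a ruthenacyclobutane, and retro-[2+2] releases the ring with the new C4=C5 bond while ethylene escapes and makes the sequence irreversible. The closest known reaction type is the ring-closing metathesis of 1,7-dienes carrying ketone, ester and allylic ether groups to cyclohexenes, for which this catalyst is the standard choice. The one ring is closed in a six-membered mode, the two alkene termini being tethered through C6, C1, C2 and C3, so only a cis ring alkene can form. No stereocentre is created; the two existing ones (C1 and C3) remain as a diastereomer mixture and are erased in the next step. The step needs cyclisation to win over intermolecular metathesis and needs the product to survive without double-bond migration or loss of benzyl alcohol; high dilution, the strain-free six-membered ring, the absence of acid and base, and immediate use of the product should secure this.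

Step 7
Reactants: 11 octadecyl 5-(benzyloxy)-6-oxocyclohex-3-ene-1-carboxylate
Product: 12 octadecyl 3-(benzyloxy)-2-hydroxybenzoate
Conditions: DDQ (1.05 equiv), toluene, 0 °C to rt; filter; aq. NaHCO3 wash
Reagents that add atoms: none
Why: In this quinone dehydrogenation the enol of 11 is a cyclohexa-1,4-diene whose C3–H and C6–H bonds are doubly allylic, so DDQ should abstract hydride and the resulting cation lose a proton to give the arene directly, with aromaticity as driving force and the hydrogen-bonded, ester-deactivated phenol resistant to further oxidation.

Step 8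
Reactants: 12 octadecyl 3-(benzyloxy)-2-hydroxybenzoate
Product: 13 octadecyl 2,3-dihydroxybenzoate (gentiside E)
Conditions: H2 (1 atm), 10% Pd/C (palladium on carbon), EtOAc/EtOH, rt
Reagents that add atoms: none
Why: Hydrogenolysis of an aryl benzyl ether over palladium on carbon cleaves the benzylic C–O bond and leaves the saturated ester, the arene and the phenols untouched, giving the catechol and toluene.

Compound list
1 | methyl 2-hydroxybut-3-enoate (racemic) | COC(=O)C(O)C=C | starting material
2 | methyl 2-(benzyloxy)but-3-enoate (racemic) | COC(=O)C(OCc1ccccc1)C=C | intermediate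
3 | 2-(benzyloxy)but-3-enoic acid (racemic) | OC(=O)C(OCc1ccccc1)C=C | intermediate
4 | Meldrum's acid (2,2-dimethyl-1,3-dioxane-4,6-dione) | CC1(C)OC(=O)CC(=O)O1 | starting material
5 | 5-[2-(benzyloxy)-1-hydroxybut-3-en-1-ylidene]-2,2-dimethyl-1,3-dioxane-4,6-dione (racemic) | CC1(C)OC(=O)C(=C(O)C(OCc2ccccc2)C=C)C(=O)O1 | intermediate
6 | 1-octadecanol | CCCCCCCCCCCCCCCCCCO | starting material
7 | 4-(benzyloxy)hexa-1,5-diene-1,3-dione (acylketene, racemic, not isolated) | C=CC(OCc1ccccc1)C(=O)C=C=O | intermediate
8 | octadecyl 4-(benzyloxy)-3-oxohex-5-enoate (racemic) | CCCCCCCCCCCCCCCCCCOC(=O)CC(=O)C(OCc1ccccc1)C=C | intermediate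
9 | allyl bromide (3-bromoprop-1-ene) | C=CCBr | starting material
10 | octadecyl 2-allyl-4-(benzyloxy)-3-oxohex-5-enoate (mixture of diastereomers) | C=CCC(C(=O)OCCCCCCCCCCCCCCCCCC)C(=O)C(OCc1ccccc1)C=C | intermediate
11 | octadecyl 5-(benzyloxy)-6-oxocyclohex-3-ene-1-carboxylate (mixture of diastereomers) | CCCCCCCCCCCCCCCCCCOC(=O)C1CC=CC(OCc2ccccc2)C1=O | intermediate
12 | octadecyl 3-(benzyloxy)-2-hydroxybenzoate | CCCCCCCCCCCCCCCCCCOC(=O)c1cccc(OCc2ccccc2)c1O | intermediate
13 | octadecyl 2,3-dihydroxybenzoate (gentiside E, achiral) | CCCCCCCCCCCCCCCCCCOC(=O)c1cccc(O)c1O | target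

Total step count: 8.
Longest linear sequence: 8 steps (1 to 13); 4, 6 and 9 are commercial and enter directly.

Steps most likely to fail

1. Step 6 (ring-closing metathesis). The enolised beta-keto ester may chelate the ruthenium carbene and stall turnover, intermolecular metathesis may give oligomers, or ruthenium hydride formed by catalyst decay may shift the double bonds. The fallback masks the ketone by reduction during ring closure, setting out from 10 and coming back at 11. NaBH4 (THF/MeOH, −20 °C) should give octadecyl 2-allyl-4-(benzyloxy)-3-hydroxyhex-5-enoate F1 as a diastereomer mixture. Ring-closing metathesis of this non-enolisable diene with the same catalyst (H2IMes)(PCy3)Cl2Ru=CHPh in dilute CH2Cl2 should give octadecyl 5-(benzyloxy)-6-hydroxycyclohex-3-ene-1-carboxylate F2. Oxidation with Dess–Martin periodinane (NaHCO3, CH2Cl2) should then return 11.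

2. Step 7 (dehydrogenation). The C3–O benzyl ether bond may ionise under the mildly acidic conditions created by the reduced quinone and a proton then be lost, which aromatises the ring with loss of benzyl alcohol and of the C3 oxygen; oxidative cleavage of the benzyl ether is a second possibility. The fallback dehydrogenates through selenium chemistry instead of hydride abstraction, setting out from 11 and coming back at 12. PhSeCl and pyridine (CH2Cl2, 0 °C) should selenate the doubly activated C1 to give octadecyl 5-(benzyloxy)-6-oxo-1-(phenylselanyl)cyclohex-3-ene-1-carboxylate F3. H2O2 (CH2Cl2, 0 °C) should oxidise it to octadecyl 5-(benzyloxy)-6-oxo-1-(phenylseleninyl)cyclohex-3-ene-1-carboxylate F4. Syn-elimination of this selenoxide towards C6–H should give octadecyl 5-(benzyloxy)-6-oxocyclohexa-1,3-diene-1-carboxylate F5, which should tautomerise at once to 12.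

3. Step 5 (allylation). A second allylation at C2, O-allylation of the enolate, or a base-promoted shift of the C5=C6 double bond into conjugation with the ketone may occur. The fallback brings the allyl group in on the nucleophile before the C2–C3 bond is made; it sets out from 3 (with 6) and comes back at 10, bypassing 5, 7 and 8. Carbonyldiimidazole (THF, rt) should convert 3 into 1-[2-(benzyloxy)but-3-enoyl]-1H-imidazole F6. Separately, DCC-mediated mono-esterification of commercial allylmalonic acid with 6 (MeCN, rt, through a carboxyketene) should give 2-[(octadecyloxy)carbonyl]pent-4-enoic acid F7. Its magnesium enolate (MgCl2, Et3N, THF/MeCN, rt) should be C-acylated by F6 to 2-allyl-2-[2-(benzyloxy)but-3-enoyl]malonic acid mono-octadecyl ester F8, which should lose CO2 on mild acidic work-up (Masamune–Brooks-type decarboxylative Claisen condensation) to give 10.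

Further compounds
F1 | step 6 | octadecyl 2-allyl-4-(benzyloxy)-3-hydroxyhex-5-enoate (mixture of diastereomers) | C=CCC(C(=O)OCCCCCCCCCCCCCCCCCC)C(O)C(OCc1ccccc1)C=C
F2 | step 6 | octadecyl 5-(benzyloxy)-6-hydroxycyclohex-3-ene-1-carboxylate (mixture of diastereomers) | CCCCCCCCCCCCCCCCCCOC(=O)C1CC=CC(OCc2ccccc2)C1O
F3 | step 7 | octadecyl 5-(benzyloxy)-6-oxo-1-(phenylselanyl)cyclohex-3-ene-1-carboxylate (mixture of diastereomers) | CCCCCCCCCCCCCCCCCCOC(=O)C1([Se]c2ccccc2)CC=CC(OCc2ccccc2)C1=O
F4 | step 7 | octadecyl 5-(benzyloxy)-6-oxo-1-(phenylseleninyl)cyclohex-3-ene-1-carboxylate (mixture of diastereomers) | CCCCCCCCCCCCCCCCCCOC(=O)C1([Se](=O)c2ccccc2)CC=CC(OCc2ccccc2)C1=O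
F5 | step 7 | octadecyl 5-(benzyloxy)-6-oxocyclohexa-1,3-diene-1-carboxylate (racemic) | CCCCCCCCCCCCCCCCCCOC(=O)C1=CC=CC(OCc2ccccc2)C1=O
F6 | step 5 | 1-[2-(benzyloxy)but-3-enoyl]-1H-imidazole (racemic) | C=CC(OCc1ccccc1)C(=O)n1ccnc1
F7 | step 5 | 2-[(octadecyloxy)carbonyl]pent-4-enoic acid (racemic) | C=CCC(C(=O)O)C(=O)OCCCCCCCCCCCCCCCCCC
F8 | step 5 | 2-allyl-2-[2-(benzyloxy)but-3-enoyl]malonic acid mono-octadecyl ester (mixture of diastereomers) | C=CCC(C(=O)O)(C(=O)OCCCCCCCCCCCCCCCCCC)C(=O)C(OCc1ccccc1)C=C
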